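The cyclohexene ring is opened at C1–C2 (shikimate numbering). The key step exploits the 1,3-relation between carboxyl-bearing C1 and oxygenated C3, a latent aldol, and the C6 methylene next to the trans C5/C4 diester; together they spell a 3-deoxy-D-arabino-heptulosonate, that is D-glucal carboxylated at its C1. The precursor is the methyl ketopyranoside of this sugar with an exocyclic C6=C7 enol ether and both chiral esters in place. In one operation catalytic Hg(OCOCF3)2 in wet acetone hydrates the enol ether, unzips the pyranose ring to an α-keto ester and a mercury enolate, and closes the carbocycle by aldol addition to a dehydroquinate diester. Dehydration, 1,2-reduction and inverting acetylation at C3 complete the target.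

Key step: step 12

Remark on locants: sugar-derived compounds carry ulosonate locants (C1 ester carbon, C2 anomeric carbon, C7 terminal carbon) and carbocycles carry shikimate locants. Ulosonate C2, C3, C4, C5, C6, C7 become shikimate C1, C6, C5, C4, C3, C2.
Remark on names: once ulosonate C6 is trigonal, only C4 and C5 remain as chain stereocentres, so the enol ether and its open-chain forms take the prefix D-threo.
Assumption: both chiral acids are bought as single enantiomers.

Step 1
Reactants: 1 D-glucal
Product: 2 4,6-O-(di-tert-butylsilanediyl)-D-glucal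
Conditions: tBu2Si(OTf)2, pyridine, DMF, −40 °C
Reagents that add atoms: di-tert-butylsilyl bis(trifluoromethanesulfonate), CC(C)(C)[Si](OS(=O)(=O)C(F)(F)F)(OS(=O)(=O)C(F)(F)F)C(C)(C)C
Why: Cyclic silylene protection of a 1,3-diol: the bis-triflate bridges O4 and O6 in a trans-fused six-membered ring and leaves only the allylic O3–H free, so the two secondary oxygens that will carry different esters are told apart at the outset without touching a stereocentre.

Step 2
Reactants: 2 4,6-O-(di-tert-butylsilanediyl)-D-glucal
Product: 3 4,6-O-(di-tert-butylsilanediyl)-3-O-triisopropylsilyl-D-glucal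
Conditions: TIPSOTf, 2,6-lutidine, CH2Cl2, 0 °C
Reagents that add atoms: triisopropylsilyl trifluoromethanesulfonate, CC(C)[Si](OS(=O)(=O)C(F)(F)F)(C(C)C)C(C)C
Why: Silyl ether formation with a silyl triflate and a hindered pyridine base; TIPS has no Si–CH3 group that t-BuLi could deprotonate in step 3, and it outlasts the silylene in step 6.

Step 3
Reactants: 3 4,6-O-(di-tert-butylsilanediyl)-3-O-triisopropylsilyl-D-glucal; 4 methyl chloroformate
Product: 6 methyl 2,6-anhydro-3-deoxy-5,7-O-(di-tert-butylsilanediyl)-4-O-triisopropylsilyl-D-arabino-hept-2-enonate, via 1-lithioglucal 5 (not isolated)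
Conditions: t-BuLi, THF, −78 → 0 °C; then cannulated into excess ClCO2Me, THF, −78 °C
Reagents that add atoms: methyl chloroformate, COC(=O)Cl
Why: Vinylic deprotonation of a fully silylated glycal at C1 (α-alkoxy vinyllithium formation) followed by C-acylation; inverse addition into excess chloroformate at −78 °C keeps 5 from adding a second time to the new ester.

Step 4
Reactants: 6 methyl 2,6-anhydro-3-deoxy-5,7-O-(di-tert-butylsilanediyl)-4-O-triisopropylsilyl-D-arabino-hept-2-enonate
Product: 7 methyl [methyl 3-deoxy-3-iodo-5,7-O-(di-tert-butylsilanediyl)-4-O-triisopropylsilyl-α-D-manno-hept-2-ulopyranosid]onate (axial iodine at C3, axial OMe and equatorial CO2Me at C2)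
Conditions: NIS, MeOH/CH2Cl2, 0 °C → rt, dark
Reagents that add atoms: N-iodosuccinimide, O=C1CCC(=O)N1I; methanol, CO
Why: Iodoalkoxylation of a 2,3-unsaturated ulosonate, chosen because the ester on C2 destabilises the oxocarbenium ion and makes plain acid-catalysed addition of methanol unreliable; in the locked half-chair the iodonium ion should be opened trans-diaxially by methanol at the oxygen-bearing C2, and both new centres are erased later (C3 in step 5, C2 in step 12), so any stereoisomers converge.

Step 5
Reactants: 7 methyl [methyl 3-deoxy-3-iodo-5,7-O-(di-tert-butylsilanediyl)-4-O-triisopropylsilyl-α-D-manno-hept-2-ulopyranosid]onate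
Product: 8 methyl [methyl 3-deoxy-5,7-O-(di-tert-butylsilanediyl)-4-O-triisopropylsilyl-α-D-arabino-hept-2-ulopyranosid]onate
Conditions: Bu3SnH, AIBN (cat.), toluene, 80 °C
Reagents that add atoms: none
Why: Radical chain dehalogenation with tin hydride removes the secondary iodide under neutral conditions that leave silyl ethers, ketal and ester alone, and C3 becomes the methylene that ends as C6 of the target.

Step 6
Reactants: 8 methyl [methyl 3-deoxy-5,7-O-(di-tert-butylsilanediyl)-4-O-triisopropylsilyl-α-D-arabino-hept-2-ulopyranosid]onate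
Product: 9 methyl (methyl 3-deoxy-4-O-triisopropylsilyl-α-D-arabino-hept-2-ulopyranosid)onate (5,7-diol)
Conditions: HF·pyridine, pyridine/THF, 0 °C
Reagents that add atoms: none
Why: Chemoselective fluoride desilylation: a cyclic di-tert-butylsilylene is cleaved by buffered HF at 0 °C much faster than a secondary TIPS ether, and the ester-deactivated methyl ketoside does not ionise in this weak acid.

Step 7
Reactants: 9 methyl (methyl 3-deoxy-4-O-triisopropylsilyl-α-D-arabino-hept-2-ulopyranosid)onate
Product: 10 methyl (methyl 3,7-dideoxy-7-iodo-4-O-triisopropylsilyl-α-D-arabino-hept-2-ulopyranosid)onate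
Conditions: I2, PPh3, imidazole, THF, 0 °C → rt
Reagents that add atoms: iodine, II
Why: Garegg–Samuelsson iodination (Appel-type SN2 on an alkoxyphosphonium salt) is selective for the primary C7 hydroxyl, because the secondary O5–H between the TIPS ether and C6 is too hindered to be displaced.

Step 8
Reactants: 10 methyl (methyl 3,7-dideoxy-7-iodo-4-O-triisopropylsilyl-α-D-arabino-hept-2-ulopyranosid)onate; 11 (R)-2-methylbutanoic acid
Product: 12 methyl (methyl 3,7-dideoxy-7-iodo-5-O-[(R)-2-methylbutanoyl]-4-O-triisopropylsilyl-α-D-arabino-hept-2-ulopyranosid)onate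
Conditions: DIC, DMAP, CH2Cl2, 0 °C → rt
Reagents that add atoms: (R)-2-methylbutanoic acid, CC[C@@H](C)C(=O)O
Why: Steglich esterification of the only free hydroxyl, so the ester can land only on O5; the ring centres are not involved, and the α-centre of a simple alkanoic acid is not enolised by DMAP at or below room temperature.

Step 9
Reactants: 12 methyl (methyl 3,7-dideoxy-7-iodo-5-O-[(R)-2-methylbutanoyl]-4-O-triisopropylsilyl-α-D-arabino-hept-2-ulopyranosid)onate
Product: 13 methyl (methyl 3,7-dideoxy-7-iodo-5-O-[(R)-2-methylbutanoyl]-α-D-arabino-hept-2-ulopyranosid)onate (free O4–H)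
Conditions: HF·pyridine (excess), THF, rt, polyethylene flask
Reagents that add atoms: none
Why: Fluoride desilylation in a mildly acidic medium, in which the primary iodide, the esters and the ketoside persist and O5→O4 acyl migration, a base-promoted process, is not expected.

Step 10
Reactants: 13 methyl (methyl 3,7-dideoxy-7-iodo-5-O-[(R)-2-methylbutanoyl]-α-D-arabino-hept-2-ulopyranosid)onate; 14 (S)-3-methylpentanoic acid
Product: 15 methyl (methyl 3,7-dideoxy-7-iodo-4-O-[(S)-3-methylpentanoyl]-5-O-[(R)-2-methylbutanoyl]-α-D-arabino-hept-2-ulopyranosid)onate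
Conditions: DIC, DMAP (cat.), CH2Cl2, 0 °C → rt
Reagents that add atoms: (S)-3-methylpentanoic acid, CC[C@H](C)CC(=O)O
Why: Steglich esterification of the unhindered equatorial O4–H next to the C3 methylene should be faster than any acyl migration, and the β-stereocentre of the acid cannot epimerise.

Step 11
Reactants: 15 methyl (methyl 3,7-dideoxy-7-iodo-4-O-[(S)-3-methylpentanoyl]-5-O-[(R)-2-methylbutanoyl]-α-D-arabino-hept-2-ulopyranosid)onate
Product: 16 methyl (methyl 3,7-dideoxy-4-O-[(S)-3-methylpentanoyl]-5-O-[(R)-2-methylbutanoyl]-α-D-threo-hept-6-en-2-ulopyranosid)onate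
Conditions: DBU, THF, 65 °C
Reagents that add atoms: none
Why: E2 dehydroiodination by an amidine base, the standard entry to exocyclic enol ethers from ω-iodo pyranosides; C6–H is the only hydrogen next to the leaving group, the C3 methylene is not acidified by the ketal carbon, and the ester α-centres are far too weakly acidic for DBU.

Step 12
Reactants: 16 methyl (methyl 3,7-dideoxy-4-O-[(S)-3-methylpentanoyl]-5-O-[(R)-2-methylbutanoyl]-α-D-threo-hept-6-en-2-ulopyranosid)onate
Product: 18 methyl (1R,4S,5R)-3-dehydroquinate 4-[(R)-2-methylbutanoate] 5-[(S)-3-methylpentanoate] (C1 hydroxyl axial, cis to O4, trans to O5), via acyclic 7-mercurio 2,6-diketo ester 17 (not isolated)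
Conditions: Hg(OCOCF3)2 (10 mol %), acetone/H2O 2:1, rt
Reagents that add atoms: water, O
Why: Proposed new method: divalent mercury adds to the terminal C7 of the electron-rich exocyclic enol ether and water adds to C6, the new C6 hemiketal collapses, and the former ring oxygen is left on C2 as a methyl hemiketal that sheds methanol, which gives the open-chain α-keto ester and α-mercurio ketone 17. The mercury enolate of 17 attacks the C2 keto group, forms the shikimate C1–C2 bond by a 6-(enolendo)-exo-trig aldol closure of the cyclohexane ring, and protonolysis of the mercury aldolate returns the catalyst. The closest known reaction type is the Ferrier carbocyclisation of aldohex-5-enopyranosides, which tolerates O-acyl groups; what is new is that a ketoside releases a ketone acceptor and a tertiary carbinol is formed, which is made plausible by the high electrophilicity of an α-keto ester and by the spontaneous cyclisation of the related free enol-pyranose acid to dehydroquinate in water. The one new centre, C1, should be set by a chair transition state with O4, O5 and CO2Me equatorial and the acceptor oxygen axial, bridged to the enolate oxygen by mercury, so the hydroxyl ends up axial (1R), and this centre is erased in step 13 in any case. The step needs aldol addition to be faster than loss of the C5 acyloxy group, which is β to both ketones, and this is secured by the regiospecific, non-basic generation of the enolate at shikimate C2 only and by the near-neutral medium.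

Step 13
Reactants: 18 methyl (1R,4S,5R)-3-dehydroquinate 4-[(R)-2-methylbutanoate] 5-[(S)-3-methylpentanoate]
Product: 20 methyl (4S,5R)-3-dehydroshikimate 4-[(R)-2-methylbutanoate] 5-[(S)-3-methylpentanoate], via C1 mesylate 19 (not isolated)
Conditions: MsCl, Et3N, CH2Cl2, −30 → 0 °C; pH 7 buffer quench
Reagents that add atoms: none
Why: Mesylation of the tertiary alcohol through sulfene followed by E1cB elimination in the same flask: free hydroxide would be a worse leaving group than the C5 carboxylate, whereas the axial C1 mesylate overlaps with the enolate formed at the C2 methylene and leaves first while the equatorial C5 acyloxy group is misaligned, so only the C1=C2 enone should form.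

Step 14
Reactants: 20 methyl (4S,5R)-3-dehydroshikimate 4-[(R)-2-methylbutanoate] 5-[(S)-3-methylpentanoate]
Product: 21 methyl 3-epi-shikimate 4-[(R)-2-methylbutanoate] 5-[(S)-3-methylpentanoate] (O3 trans to O4, O4 trans to O5)
Conditions: NaBH4, CeCl3·7H2O, MeOH, −78 °C; AcOH quench
Reagents that add atoms: none
Why: Luche reduction: cerium-activated borohydride adds 1,2 rather than 1,4 to the ene-keto ester, and axial delivery to the half-chair with O4 and O5 equatorial should set C3 with a pseudo-equatorial hydroxyl trans to O4.

Step 15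
Reactants: 21 methyl 3-epi-shikimate 4-[(R)-2-methylbutanoate] 5-[(S)-3-methylpentanoate]; 22 acetic acid
Product: 23 methyl (3R,4S,5R)-3-acetoxy-4-[(R)-2-methylbutanoyloxy]-5-[(S)-3-methylpentanoyloxy]cyclohex-1-ene-1-carboxylate (CNP0188172.1)
Conditions: AcOH, PPh3, DIAD, toluene, 0 °C → rt
Reagents that add atoms: acetic acid, CC(=O)O
Why: Mitsunobu esterification: SN2 displacement of the allylic alkoxyphosphonium ion by acetate inverts C3 to the required O3/O4-cis (3R) configuration, and the SN2′ path is disfavoured because it would attack the fully substituted C1 and break the conjugation with the ester.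

Compound list
1 | D-glucal | OC[C@H]1OC=C[C@@H](O)[C@@H]1O | starting material
2 | 4,6-O-(di-tert-butylsilanediyl)-D-glucal | O[C@@H]1C=CO[C@@H]2CO[Si](C(C)(C)C)(C(C)(C)C)O[C@@H]12 | intermediate
3 | 4,6-O-(di-tert-butylsilanediyl)-3-O-triisopropylsilyl-D-glucal | CC(C)[Si](C(C)C)(C(C)C)O[C@@H]1C=CO[C@@H]2CO[Si](C(C)(C)C)(C(C)(C)C)O[C@@H]12 | intermediate
4 | methyl chloroformate | COC(=O)Cl | starting material
5 | 1-lithio derivative of 3 | CC(C)[Si](C(C)C)(C(C)C)O[C@@H]1C=C([Li])O[C@@H]2CO[Si](C(C)(C)C)(C(C)(C)C)O[C@@H]12 | intermediate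
6 | methyl 2,6-anhydro-3-deoxy-5,7-O-(di-tert-butylsilanediyl)-4-O-triisopropylsilyl-D-arabino-hept-2-enonate | CC(C)[Si](C(C)C)(C(C)C)O[C@@H]1C=C(C(=O)OC)O[C@@H]2CO[Si](C(C)(C)C)(C(C)(C)C)O[C@@H]12 | intermediate
7 | methyl [methyl 3-deoxy-3-iodo-5,7-O-(di-tert-butylsilanediyl)-4-O-triisopropylsilyl-α-D-manno-hept-2-ulopyranosid]onate | CC(C)[Si](C(C)C)(C(C)C)O[C@@H]1[C@H](I)[C@](OC)(C(=O)OC)O[C@@H]2CO[Si](C(C)(C)C)(C(C)(C)C)O[C@@H]12 | intermediate
8 | methyl [methyl 3-deoxy-5,7-O-(di-tert-butylsilanediyl)-4-O-triisopropylsilyl-α-D-arabino-hept-2-ulopyranosid]onate | CC(C)[Si](C(C)C)(C(C)C)O[C@@H]1C[C@](OC)(C(=O)OC)O[C@@H]2CO[Si](C(C)(C)C)(C(C)(C)C)O[C@@H]12 | intermediate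
9 | methyl (methyl 3-deoxy-4-O-triisopropylsilyl-α-D-arabino-hept-2-ulopyranosid)onate | COC(=O)[C@@]1(OC)C[C@@H](O[Si](C(C)C)(C(C)C)C(C)C)[C@H](O)[C@@H](CO)O1 | intermediate
10 | methyl (methyl 3,7-dideoxy-7-iodo-4-O-triisopropylsilyl-α-D-arabino-hept-2-ulopyranosid)onate | COC(=O)[C@@]1(OC)C[C@@H](O[Si](C(C)C)(C(C)C)C(C)C)[C@H](O)[C@@H](CI)O1 | intermediate
11 | (R)-2-methylbutanoic acid | CC[C@@H](C)C(=O)O | starting material
12 | methyl (methyl 3,7-dideoxy-7-iodo-5-O-[(R)-2-methylbutanoyl]-4-O-triisopropylsilyl-α-D-arabino-hept-2-ulopyranosid)onate | COC(=O)[C@@]1(OC)C[C@@H](O[Si](C(C)C)(C(C)C)C(C)C)[C@H](OC(=O)[C@H](C)CC)[C@@H](CI)O1 | intermediate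
13 | methyl (methyl 3,7-dideoxy-7-iodo-5-O-[(R)-2-methylbutanoyl]-α-D-arabino-hept-2-ulopyranosid)onate | COC(=O)[C@@]1(OC)C[C@@H](O)[C@H](OC(=O)[C@H](C)CC)[C@@H](CI)O1 | intermediate
14 | (S)-3-methylpentanoic acid | CC[C@H](C)CC(=O)O | starting material
15 | methyl (methyl 3,7-dideoxy-7-iodo-4-O-[(S)-3-methylpentanoyl]-5-O-[(R)-2-methylbutanoyl]-α-D-arabino-hept-2-ulopyranosid)onate | COC(=O)[C@@]1(OC)C[C@@H](OC(=O)C[C@@H](C)CC)[C@H](OC(=O)[C@H](C)CC)[C@@H](CI)O1 | intermediate
16 | methyl (methyl 3,7-dideoxy-4-O-[(S)-3-methylpentanoyl]-5-O-[(R)-2-methylbutanoyl]-α-D-threo-hept-6-en-2-ulopyranosid)onate | COC(=O)[C@@]1(OC)C[C@@H](OC(=O)C[C@@H](C)CC)[C@H](OC(=O)[C@H](C)CC)C(=C)O1 | intermediate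
17 | methyl 3,7-dideoxy-4-O-[(S)-3-methylpentanoyl]-5-O-[(R)-2-methylbutanoyl]-7-(trifluoroacetoxymercurio)-D-threo-hept-2,6-diulosonate | COC(=O)C(=O)C[C@@H](OC(=O)C[C@@H](C)CC)[C@H](OC(=O)[C@H](C)CC)C(=O)C[Hg]OC(=O)C(F)(F)F | intermediate
18 | methyl (1R,4S,5R)-3-dehydroquinate 4-[(R)-2-methylbutanoate] 5-[(S)-3-methylpentanoate] | COC(=O)[C@]1(O)CC(=O)[C@@H](OC(=O)[C@H](C)CC)[C@H](OC(=O)C[C@@H](C)CC)C1 | intermediate
19 | 1-O-methanesulfonyl derivative of 18 | COC(=O)[C@]1(OS(C)(=O)=O)CC(=O)[C@@H](OC(=O)[C@H](C)CC)[C@H](OC(=O)C[C@@H](C)CC)C1 | intermediate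
20 | methyl (4S,5R)-3-dehydroshikimate 4-[(R)-2-methylbutanoate] 5-[(S)-3-methylpentanoate] | COC(=O)C1=CC(=O)[C@@H](OC(=O)[C@H](C)CC)[C@H](OC(=O)C[C@@H](C)CC)C1 | intermediate
21 | methyl 3-epi-shikimate 4-[(R)-2-methylbutanoate] 5-[(S)-3-methylpentanoate] | COC(=O)C1=C[C@H](O)[C@@H](OC(=O)[C@H](C)CC)[C@H](OC(=O)C[C@@H](C)CC)C1 | intermediate
22 | acetic acid | CC(=O)O | starting material
23 | methyl (3R,4S,5R)-3-acetoxy-4-[(R)-2-methylbutanoyloxy]-5-[(S)-3-methylpentanoyloxy]cyclohex-1-ene-1-carboxylate | CC[C@H](C)CC(=O)O[C@@H]1CC(C(=O)OC)=C[C@@H](OC(C)=O)[C@H]1OC(=O)[C@H](C)CC | target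

Total step count: 15
Longest linear sequence: 15 steps (from 1 to 23)

Steps most likely to fail

1. Step 12.
- **What may go wrong:** The carbon–mercury bond may undergo protonolysis, or the enol ether may simply hydrolyse in acid, before the carbon–carbon bond forms. The addition may be slow because the keto ester rests as its hydrate in the wet medium. The C5 acyloxy group may be lost by β-elimination.
- **Fallback (known chemistry only, from 16 back to 18):** Bromohydration of the enol ether with NBS in aqueous THF at 0 °C triggers the same ring opening and loss of methanol. It should give the isolable α-bromo ketone methyl 7-bromo-3,7-dideoxy-4-O-[(S)-3-methylpentanoyl]-5-O-[(R)-2-methylbutanoyl]-D-threo-hept-2,6-diulosonate F1. Activated zinc dust in dry THF (0 °C → rt) then makes the zinc enolate at the same carbon, now without water to hydrate the acceptor. An intramolecular Reformatsky-type aldol followed by an NH4Cl quench should give 18.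

2. Step 13.
- **What may go wrong:** After the wanted elimination, the amine base may enolise the enone toward C4 or deprotonate C6. Either event expels the C5 carboxylate and aromatises the ring.
- **Fallback (from 18 back to 20):** A thermal syn-elimination without external base replaces the base-induced E1cB process. The Burgess reagent, methyl N-(triethylammoniosulfonyl)carbamate, in toluene at rt should convert the tertiary alcohol into the 1-O-[N-(methoxycarbonyl)sulfamoyl] derivative of the dehydroquinate diester F2. On warming to about 50 °C this should remove the more acidic C2 hydrogen intramolecularly and give 20.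

3. Step 15.
- **What may go wrong:** The neighbouring C4 ester carbonyl may take part in the departure of the phosphine oxide, which scrambles acyl groups between O3 and O4 or gives retention. Elimination to a diene followed by aromatisation is also possible.
- **Fallback (from 20 back to 23, bypassing 21):** No leaving group is ever placed on C3. A Corey–Bakshi–Shibata reduction is run with BH3·SMe2 in toluene at −40 °C. It uses the antipode of the B-methyl oxazaborolidine catalyst that delivers hydride to the face of C3 anti to O4; both antipodes are commercial, and the choice is settled on a small scale. It should give methyl shikimate 4-[(R)-2-methylbutanoate] 5-[(S)-3-methylpentanoate] F3. This is acetylated at once with retention (Ac2O, pyridine, 0 °C), before O4→O3 acyl migration can set in, to give 23.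

Further compounds
F1 | step 12 | methyl 7-bromo-3,7-dideoxy-4-O-[(S)-3-methylpentanoyl]-5-O-[(R)-2-methylbutanoyl]-D-threo-hept-2,6-diulosonate | COC(=O)C(=O)C[C@@H](OC(=O)C[C@@H](C)CC)[C@H](OC(=O)[C@H](C)CC)C(=O)CBr
F2 | step 13 | 1-O-[N-(methoxycarbonyl)sulfamoyl] derivative of methyl 3-dehydroquinate 4-[(R)-2-methylbutanoate] 5-[(S)-3-methylpentanoate] | COC(=O)[C@]1(OS(=O)(=O)NC(=O)OC)CC(=O)[C@@H](OC(=O)[C@H](C)CC)[C@H](OC(=O)C[C@@H](C)CC)C1
F3 | step 15 | methyl shikimate 4-[(R)-2-methylbutanoate] 5-[(S)-3-methylpentanoate] | COC(=O)C1=C[C@@H](O)[C@@H](OC(=O)[C@H](C)CC)[C@H](OC(=O)C[C@@H](C)CC)C1
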